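**Plan**
- Retrosynthesis: the 5-O protecting group, the 3-O–CH3 bond and the C3–O bond are removed first, which leads back to a 3-unsubstituted flavone. Ring C is then cut at C4a–C4, C4–C3 and O1–C2 in one operation.
- Enabling feature: C4 is a single carbonyl carbon bonded only to C4a and C3, so it can be supplied as CO. C4a is the only non-oxygenated carbon of ring A and lies between C5–O and C8a–O1, so it maps onto the one C–H of a 4,5,6-trimethoxyresorcinol. That is the only site open to iodine, and because the three methoxy groups are mirror-related, either flanking oxygen may become O1.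
- Forward: rings A (from 2,3,4-trimethoxybenzaldehyde) and B (alkyne from 2,5-dimethoxybenzaldehyde) are carried in intact. Ring C is the only ring built, in the Pd/CO three-component annulation.
- One resorcinol oxygen is benzylated before the second is unveiled. This avoids a statistical protection, and the annulation gives the 5-O-protected flavone directly, ready for C3 lithiation–borylation–oxidation, O-methylation and hydrogenolysis.
- Stereochemistry: the target has no stereocentre, so nothing has to be set or preserved.

Key step: step 7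

Remark on the chemistry: the target is achiral (no stereocentre, and free rotation about C2–C1′ is assumed), so the compound is its own single stereoisomer.

**Step 1**
Reactants: 1 2,3,4-trimethoxybenzaldehyde
Product: 2 5-bromo-2,3,4-trimethoxybenzaldehyde
Conditions: NBS, DMF, rt, dark
Reagents that add atoms: N-bromosuccinimide, O=C1CCC(=O)N1Br
Why: Electrophilic aromatic bromination should go to C5, which is para to the 2-OMe, ortho to the 4-OMe and meta to the formyl group, whereas C6 is activated only by the twisted, weakly donating 3-OMe.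

**Step 2**
Reactants: 2 5-bromo-2,3,4-trimethoxybenzaldehyde
Product: 4 5-bromo-2,3,4-trimethoxyphenol, via aryl formate 3 (not isolated)
Conditions: mCPBA, CH2Cl2, 0 °C to rt; NaHCO3 wash; then K2CO3 (cat.), MeOH, rt
Reagents that add atoms: 3-chloroperbenzoic acid, O=C(OO)c1cccc(Cl)c1
Why: In this Baeyer–Villiger (Dakin-type) oxidation the aryl group, enriched by ortho and para methoxy groups, should migrate in preference to hydride, and the labile formate is methanolysed under mild base that leaves the aryl bromide untouched.

**Step 3**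
Reactants: 4 5-bromo-2,3,4-trimethoxyphenol
Product: 5 1-(benzyloxy)-5-bromo-2,3,4-trimethoxybenzene
Conditions: BnBr, K2CO3, DMF, rt
Reagents that add atoms: benzyl bromide, BrCc1ccccc1
Why: Williamson etherification of the only phenol marks the future 5-oxygen before the second oxygen exists, so the two resorcinol positions are differentiated without a statistical step.

**Step 4**
Reactants: 5 1-(benzyloxy)-5-bromo-2,3,4-trimethoxybenzene
Product: 8 5-(benzyloxy)-2,3,4-trimethoxyphenol, via aryllithium 6 (not isolated), via dimethyl arylboronate 7 (not isolated)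
Conditions: n-BuLi, THF, −78 °C; B(OMe)3, −78 °C to rt; AcOH, 30% H2O2, 0 °C to rt
Reagents that add atoms: hydrogen peroxide, OO (the new oxygen); trimethyl borate, COB(OC)OC (boron unit of 7 only); n-butyllithium, [Li]CCCC (lithium of 6 only)
Why: Bromine–lithium exchange is faster at −78 °C than any benzylic deprotonation, and borate trapping followed by peroxide-induced 1,2-aryl migration (ipso-hydroxylation of an arylboronate) puts the oxygen exactly where the bromine was.

**Step 5**
Reactants: 8 5-(benzyloxy)-2,3,4-trimethoxyphenol
Product: 9 3-(benzyloxy)-2-iodo-4,5,6-trimethoxyphenol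
Conditions: NIS, CH2Cl2, 0 °C, dark
Reagents that add atoms: N-iodosuccinimide, O=C1CCC(=O)N1I
Why: Electrophilic aromatic iodination has only one C–H available on the activated ring, ortho to both the OH and the OBn group, and the unactivated phenyl ring of the benzyl group cannot compete.

**Step 6**
Reactants: 10 2,5-dimethoxybenzaldehyde
Product: 11 2-ethynyl-1,4-dimethoxybenzene
Conditions: Ohira–Bestmann reagent, K2CO3, MeOH, rt
Reagents that add atoms: dimethyl (1-diazo-2-oxopropyl)phosphonate, COP(=O)(OC)C(=[N+]=[N-])C(C)=O
Why: The Seyferth–Gilbert homologation in its Ohira–Bestmann form converts non-enolisable aryl aldehydes into terminal alkynes through olefination, loss of N2 and 1,2-hydride shift under conditions harmless to aryl methyl ethers.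

**Step 7**
Reactants: 9 3-(benzyloxy)-2-iodo-4,5,6-trimethoxyphenol; 11 2-ethynyl-1,4-dimethoxybenzene; 12 carbon monoxide
Product: 15 5-(benzyloxy)-2-(2,5-dimethoxyphenyl)-6,7,8-trimethoxy-4H-chromen-4-one, via ynone 13 (not isolated), via enaminone 14 (not isolated)
Conditions: PdCl2(dppf) (5 mol %), CO (20 bar), Et2NH, 120 °C, autoclave
Reagents that add atoms: carbon monoxide (12), [C-]#[O+]; diethylamine, CCNCC (amino group of 14 only)
Why: Pd(0) inserts into the C–I bond of 9, CO migrates in to give the aroyl-palladium species, and amine-assisted transfer of the acetylide of 11 with reductive elimination forges C4a–C4 and C4–C3 in ynone 13; Et2NH then adds to the aryl-bearing alkyne carbon to give enaminone 14, whose free phenol oxygen attacks that same carbon and expels the amine, forming O1–C2. The closest known reaction type is the palladium-catalysed carbonylative annulation of 2-iodophenols with terminal arylacetylenes in a secondary amine (carbonylative Sonogashira coupling, then oxa-Michael addition–elimination), which is established for flavones. Ring C is the only ring closed, formally 6-endo-dig with respect to the ynone and in practice a 6-endo-trig addition–elimination on the enaminone. No stereocentre is created. Three selectivities are needed: flavone over five-ring aurone closure, secured by passing through the enaminone, in which the carbon next to the carbonyl is no longer electrophilic; CO uptake before alkynylation, secured by 20 bar CO, the absence of copper and the two ortho substituents that speed up migratory insertion; and a single cyclising oxygen, secured by the benzyl ether on the other one. The chelating ferrocenyl diphosphine and 120 °C are chosen to carry the slow oxidative addition of this electron-rich, doubly ortho-flanked iodide.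

**Step 8**
Reactants: 15 5-(benzyloxy)-2-(2,5-dimethoxyphenyl)-6,7,8-trimethoxy-4H-chromen-4-one
Product: 18 5-(benzyloxy)-2-(2,5-dimethoxyphenyl)-3-hydroxy-6,7,8-trimethoxy-4H-chromen-4-one, via 3-lithioflavone 16 (not isolated), via flavone-3-boronate 17 (not isolated)
Conditions: LDA, THF, −78 °C; B(OMe)3, −78 °C to 0 °C; AcOH, 30% H2O2, 0 °C to rt
Reagents that add atoms: hydrogen peroxide, OO (the 3-oxygen); trimethyl borate, COB(OC)OC (boron unit of 17 only); lithium diisopropylamide, [Li]N(C(C)C)C(C)C (lithium of 16 only)
Why: C3 lithiation of flavones with LDA, borate trapping and peroxide oxidation is a known route to flavonols; here C3–H is the only acidic C–H, and the lithium can be held by the C4 carbonyl and the 2′-methoxy oxygen.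

**Step 9**
Reactants: 18 5-(benzyloxy)-2-(2,5-dimethoxyphenyl)-3-hydroxy-6,7,8-trimethoxy-4H-chromen-4-one
Product: 19 5-(benzyloxy)-2-(2,5-dimethoxyphenyl)-3,6,7,8-tetramethoxy-4H-chromen-4-one
Conditions: MeI, K2CO3, acetone, reflux
Reagents that add atoms: iodomethane, CI
Why: Williamson-type O-methylation acts on the acidic enolic 3-OH, which is the only free hydroxyl in the molecule.

**Step 10**
Reactants: 19 5-(benzyloxy)-2-(2,5-dimethoxyphenyl)-3,6,7,8-tetramethoxy-4H-chromen-4-one
Product: 20 grantioidinin (5-hydroxy-3,6,7,8,2′,5′-hexamethoxyflavone)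
Conditions: H2 (1 atm), 10% Pd/C, EtOAc/MeOH, rt
Reagents that add atoms: none
Why: Catalytic hydrogenolysis cleaves the benzyl aryl ether, while the methyl ethers and the tetrasubstituted, vinylogous-ester C2=C3 bond should stay inert at atmospheric pressure.

**Compound list**
1 | 2,3,4-trimethoxybenzaldehyde | COc1ccc(C=O)c(OC)c1OC | starting material
2 | 5-bromo-2,3,4-trimethoxybenzaldehyde | COc1c(Br)cc(C=O)c(OC)c1OC | intermediate
3 | 5-bromo-2,3,4-trimethoxyphenyl formate | COc1c(Br)cc(OC=O)c(OC)c1OC | intermediate (not isolated)
4 | 5-bromo-2,3,4-trimethoxyphenol | COc1c(Br)cc(O)c(OC)c1OC | intermediate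
5 | 1-(benzyloxy)-5-bromo-2,3,4-trimethoxybenzene | COc1c(Br)cc(OCc2ccccc2)c(OC)c1OC | intermediate
6 | [5-(benzyloxy)-2,3,4-trimethoxyphenyl]lithium | [Li]c1cc(OCc2ccccc2)c(OC)c(OC)c1OC | intermediate (not isolated)
7 | dimethyl [5-(benzyloxy)-2,3,4-trimethoxyphenyl]boronate | COB(OC)c1cc(OCc2ccccc2)c(OC)c(OC)c1OC | intermediate (not isolated)
8 | 5-(benzyloxy)-2,3,4-trimethoxyphenol | COc1c(O)cc(OCc2ccccc2)c(OC)c1OC | intermediate
9 | 3-(benzyloxy)-2-iodo-4,5,6-trimethoxyphenol | COc1c(O)c(I)c(OCc2ccccc2)c(OC)c1OC | intermediate
10 | 2,5-dimethoxybenzaldehyde | COc1ccc(OC)c(C=O)c1 | starting material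
11 | 2-ethynyl-1,4-dimethoxybenzene | C#Cc1cc(OC)ccc1OC | intermediate
12 | carbon monoxide | [C-]#[O+] | starting material
13 | 1-[2-(benzyloxy)-6-hydroxy-3,4,5-trimethoxyphenyl]-3-(2,5-dimethoxyphenyl)prop-2-yn-1-one | COc1ccc(OC)c(C#CC(=O)c2c(O)c(OC)c(OC)c(OC)c2OCc2ccccc2)c1 | intermediate (not isolated)
14 | (E)-1-[2-(benzyloxy)-6-hydroxy-3,4,5-trimethoxyphenyl]-3-(diethylamino)-3-(2,5-dimethoxyphenyl)prop-2-en-1-one (geometry is lost on cyclisation) | CCN(CC)/C(=C/C(=O)c1c(O)c(OC)c(OC)c(OC)c1OCc1ccccc1)c1cc(OC)ccc1OC | intermediate (not isolated)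
15 | 5-(benzyloxy)-2-(2,5-dimethoxyphenyl)-6,7,8-trimethoxy-4H-chromen-4-one | COc1ccc(OC)c(-c2cc(=O)c3c(OCc4ccccc4)c(OC)c(OC)c(OC)c3o2)c1 | intermediate
16 | [5-(benzyloxy)-2-(2,5-dimethoxyphenyl)-6,7,8-trimethoxy-4-oxo-4H-chromen-3-yl]lithium | [Li]c1c(-c2cc(OC)ccc2OC)oc2c(OC)c(OC)c(OC)c(OCc3ccccc3)c2c1=O | intermediate (not isolated)
17 | dimethyl [5-(benzyloxy)-2-(2,5-dimethoxyphenyl)-6,7,8-trimethoxy-4-oxo-4H-chromen-3-yl]boronate | COB(OC)c1c(-c2cc(OC)ccc2OC)oc2c(OC)c(OC)c(OC)c(OCc3ccccc3)c2c1=O | intermediate (not isolated)
18 | 5-(benzyloxy)-2-(2,5-dimethoxyphenyl)-3-hydroxy-6,7,8-trimethoxy-4H-chromen-4-one | COc1ccc(OC)c(-c2oc3c(OC)c(OC)c(OC)c(OCc4ccccc4)c3c(=O)c2O)c1 | intermediate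
19 | 5-(benzyloxy)-2-(2,5-dimethoxyphenyl)-3,6,7,8-tetramethoxy-4H-chromen-4-one | COc1ccc(OC)c(-c2oc3c(OC)c(OC)c(OC)c(OCc4ccccc4)c3c(=O)c2OC)c1 | intermediate
20 | grantioidinin, 2-(2,5-dimethoxyphenyl)-5-hydroxy-3,6,7,8-tetramethoxy-4H-chromen-4-one (achiral) | COc1ccc(OC)c(-c2oc3c(OC)c(OC)c(OC)c(O)c3c(=O)c2OC)c1 | target

**Totals**
Total step count: 10.
Longest linear sequence: 9 (steps 1–5 and 7–10); step 6 is the one-step side branch.

**Steps most likely to fail**

Step 7. Oxidative addition into the electron-rich, doubly ortho-flanked C–I bond may be so slow that other processes take over. These are hydrodeiodination, capture of the aroyl-palladium species by the amine, and coupling without CO uptake followed by five-ring closure.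

The fallback sets out from 9 and 11 and makes the same ynone by carbanion chemistry instead of carbonylation.
- Alkyne 11 is deprotonated with n-BuLi (THF, −78 °C) to lithium (2,5-dimethoxyphenyl)acetylide F1.
- F1 is acylated with N-methoxy-N-methylcarbamoyl chloride to 3-(2,5-dimethoxyphenyl)-N-methoxy-N-methylprop-2-ynamide F2.
- Iodide 9 is deprotonated at oxygen with MeMgCl/LiCl and then undergoes iodine–magnesium exchange with i-PrMgCl (THF, −20 °C), giving the magnesiated chloromagnesium phenoxide F3.
- F3 adds to F2 and delivers ynone 13 on work-up.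
- Warming 13 with Et2NH in EtOH closes ring C through 14, and the route is rejoined at 15.

Step 8. Deprotonation at C3 may be incomplete, the amide base may add at C2 and open the ring, or the boronate may be protonated off before oxidation.

The fallback sets out from 15 and oxidises the C2=C3 bond directly.
- Dimethyldioxirane (acetone/CH2Cl2, 0 °C) should give the racemic cis-fused 2,3-epoxide of 15 F4.
- Catalytic p-TsOH opens F4 at C2, through a cation stabilised by O1 and ring B. Loss of the C3 proton then gives the flavonol, and the route is rejoined at 18.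

Step 5. The very electron-rich phenol may be oxidised by the iodinating agent, with oxidative loss of the para methyl group, instead of being substituted. The product may also lose iodine again under traces of acid.

The fallback sets out from 8 and installs iodine by an anionic route.
- MOMCl and i-Pr2NEt give 1-(benzyloxy)-2,3,4-trimethoxy-5-(methoxymethoxy)benzene F5.
- Directed ortho-metalation with n-BuLi (THF, −20 °C) at the C–H flanked by the two alkoxy groups gives the aryllithium F6.
- Quenching with I2 gives 1-(benzyloxy)-2-iodo-4,5,6-trimethoxy-3-(methoxymethoxy)benzene F7.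
- Brief treatment with catalytic HCl in MeOH removes the acetal, and the route is rejoined at 9.

**Further compounds**
F1 | step 7 | lithium (2,5-dimethoxyphenyl)acetylide | [Li]C#Cc1cc(OC)ccc1OC
F2 | step 7 | 3-(2,5-dimethoxyphenyl)-N-methoxy-N-methylprop-2-ynamide | CON(C)C(=O)C#Cc1cc(OC)ccc1OC
F3 | step 7 | chloromagnesium 3-(benzyloxy)-2-(chloromagnesio)-4,5,6-trimethoxyphenoxide | Cl[Mg]Oc1c([Mg]Cl)c(OCc2ccccc2)c(OC)c(OC)c1OC
F4 | step 8 | racemic cis-fused 2,3-epoxide of 15, 5-(benzyloxy)-2-(2,5-dimethoxyphenyl)-2,3-epoxy-6,7,8-trimethoxychroman-4-one (one enantiomer drawn) | O=C1c2c(OCc3ccccc3)c(OC)c(OC)c(OC)c2O[C@@]2(c3cc(OC)ccc3OC)O[C@@H]12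
F5 | step 5 | 1-(benzyloxy)-2,3,4-trimethoxy-5-(methoxymethoxy)benzene | COCOc1cc(OCc2ccccc2)c(OC)c(OC)c1OC
F6 | step 5 | [2-(benzyloxy)-3,4,5-trimethoxy-6-(methoxymethoxy)phenyl]lithium | [Li]c1c(OCOC)c(OC)c(OC)c(OC)c1OCc1ccccc1
F7 | step 5 | 1-(benzyloxy)-2-iodo-4,5,6-trimethoxy-3-(methoxymethoxy)benzene | COCOc1c(I)c(OCc2ccccc2)c(OC)c(OC)c1OC
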